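**Retrosynthetic overview**
1. The target is [(1R,2R,3S,4S)-3,4-diphenylcyclobutane-1,2-diyl]bis[(2,4-dihydroxyphenyl)methanone], the C2-symmetric, all-trans head-to-head cyclodimer of 2',4'-dihydroxychalcone. Cutting the ring bonds C1–C2 (between the two aroyl-bearing carbons) and C3–C4 (between the two phenyl-bearing carbons) gives two identical (E)-chalcones.
2. Enabling feature: in each half the ketone oxygen and the phenol oxygen ortho to it on the aryl ring form a bidentate O,O site. A chiral Sc(III)–PyBox Lewis acid bound there lowers the enone triplet energy, so only catalyst-bound chalcone is sensitised by visible light. Both ring bonds and all four stereocentres are then set in one enantioselective [2+2] photodimerisation.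
3. C1 and C2 are α to ketones and enolisable, and the all-trans isomer is the thermodynamic one, so C1/C2 epimers can be funnelled into the target series by base.
4. The 4-OH is masked as a benzyl ether and the 2-OH is left free as the catalyst handle. The chalcone comes from 2,4-dihydroxyacetophenone and benzaldehyde by Claisen–Schmidt condensation.
5. Ring order: the four benzene rings are bought; the cyclobutane is the only ring made and is closed last, followed only by hydrogenolysis.

Key step: step 3

Assumption: the ligand antipode that delivers the (1R,2R,3S,4S) series is the one used; the sense of induction is to be assigned on the first batch (CD or X-ray of 6).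

**Step 1**
Reactants: 1 2,4-dihydroxyacetophenone
Product: 2 1-[4-(benzyloxy)-2-hydroxyphenyl]ethan-1-one
Conditions: BnBr (1.05 equiv), K2CO3 (1.1 equiv), acetone, reflux
Reagents that add atoms: benzyl bromide, BrCc1ccccc1
Why: Williamson ether synthesis; the 2-OH is held in an intramolecular hydrogen bond to the ketone and is less acidic and less nucleophilic, so one equivalent of base and halide should alkylate the 4-OH selectively.

**Step 2**
Reactants: 2 1-[4-(benzyloxy)-2-hydroxyphenyl]ethan-1-one; 3 benzaldehyde
Product: 4 (E)-1-[4-(benzyloxy)-2-hydroxyphenyl]-3-phenylprop-2-en-1-one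
Conditions: KOH (50% aq., 5 equiv), EtOH, 0 °C to rt; then 1 M HCl to pH 4 at 0 °C
Reagents that add atoms: none
Why: Claisen–Schmidt (crossed aldol) condensation of a methyl ketone with a non-enolisable aldehyde, in which E1cB dehydration should give the conjugated (E)-enone as the thermodynamic isomer while the benzyl ether is inert to hydroxide.

**Step 3**
Reactants: 4 (E)-1-[4-(benzyloxy)-2-hydroxyphenyl]-3-phenylprop-2-en-1-one (two molecules)
Product: 6 [(1R,2R,3S,4S)-3,4-diphenylcyclobutane-1,2-diyl]bis{[4-(benzyloxy)-2-hydroxyphenyl]methanone}, via triplet 1,4-bis(benzylic) diradical 5 (not isolated)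
Conditions: Sc(OTf)3 (10 mol%), t-Bu-PyBox (15 mol%; antipode chosen for the drawn configuration of 6), Ru(bpy)3(PF6)2 (2.5 mol%), i-PrOAc/MeCN 3:1 (0.3 M), degassed, blue LEDs (ca. 455 nm), rt
Reagents that add atoms: none
Why: Proposed new method: chelation of the 2-hydroxyaryl ketone of 4 to Sc(III)–t-Bu-PyBox should lower the enone triplet energy below that of excited Ru(bpy)3 2+, so that only catalyst-bound 4 is sensitised (Dexter energy transfer) while free 4 stays dark; the bound triplet should add through its α-carbon to the α-carbon of a free molecule of 4, which reacts as a β-acylstyrene, to give the bis-benzylic triplet diradical 5, and 5 closes the C3–C4 bond after intersystem crossing. The closest known reaction type is the Sc(III)/PyBox-catalysed, Ru-sensitised enantioselective crossed [2+2] photocycloaddition of 2'-hydroxychalcones with styrenes and 1,3-dienes, together with the racemic Ir-sensitised head-to-head photodimerisation of chalcones; new here is that the ground-state partner is a second enone and that enantiocontrol is asked of a homodimerisation. The four-membered ring is closed in a stepwise intermolecular [2+2] mode, C1–C2 first and C3–C4 by radical–radical recombination. C1 is set by the ligand, whose tert-butyl group shields one face of the chelated enone, C2 by approach of the partner with its aroyl group anti to the bound one (trans-diaroyl), and C3/C4 during closure, in which each freely rotating benzylic radical places its phenyl trans to both neighbours. The step needs head-to-head regioselectivity, secured because only the α,α'-union gives two benzylic radicals, and all-trans diastereoselectivity, secured kinetically as described and thermodynamically because C1 and C2 are enolisable and the all-trans isomer is the most stable one, so that a C1/C2-epimer would converge on 6 with a trace of DBU. It also needs enantioselectivity, secured because the racemic background pathway requires sensitisation of unbound 4, which is energetically uphill.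

**Step 4**
Reactants: 6 [(1R,2R,3S,4S)-3,4-diphenylcyclobutane-1,2-diyl]bis{[4-(benzyloxy)-2-hydroxyphenyl]methanone}
Product: 7 [(1R,2R,3S,4S)-3,4-diphenylcyclobutane-1,2-diyl]bis[(2,4-dihydroxyphenyl)methanone]
Conditions: H2 (1 atm), 10% Pd/C, EtOAc/MeOH, rt
Reagents that add atoms: none
Why: Catalytic hydrogenolysis of the two aryl benzyl ethers, in which the ketones (deactivated by the ortho/para oxygen donors and the O–H···O=C hydrogen bond) should survive at 1 atm and no stereocentre is touched, the all-trans cyclobutane being the thermodynamic isomer in any case.

**Compound list**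
1 | 1-(2,4-dihydroxyphenyl)ethan-1-one (2,4-dihydroxyacetophenone) | CC(=O)c1ccc(O)cc1O | starting material
2 | 1-[4-(benzyloxy)-2-hydroxyphenyl]ethan-1-one | CC(=O)c1ccc(OCc2ccccc2)cc1O | intermediate
3 | benzaldehyde | O=Cc1ccccc1 | starting material
4 | (E)-1-[4-(benzyloxy)-2-hydroxyphenyl]-3-phenylprop-2-en-1-one | O=C(/C=C/c1ccccc1)c1ccc(OCc2ccccc2)cc1O | intermediate
5 | (2R,3R)-2,3-bis[4-(benzyloxy)-2-hydroxybenzoyl]-1,4-diphenylbutane-1,4-diyl (triplet diradical, not isolated) | O=C(c1ccc(OCc2ccccc2)cc1O)[C@H]([CH]c1ccccc1)[C@H](C(=O)c1ccc(OCc2ccccc2)cc1O)[CH]c1ccccc1 | intermediate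
6 | [(1R,2R,3S,4S)-3,4-diphenylcyclobutane-1,2-diyl]bis{[4-(benzyloxy)-2-hydroxyphenyl]methanone} | O=C(c1ccc(OCc2ccccc2)cc1O)[C@H]1[C@H](C(=O)c2ccc(OCc3ccccc3)cc2O)[C@@H](c2ccccc2)[C@@H]1c1ccccc1 | intermediate
7 | [(1R,2R,3S,4S)-3,4-diphenylcyclobutane-1,2-diyl]bis[(2,4-dihydroxyphenyl)methanone] | O=C(c1ccc(O)cc1O)[C@H]1[C@H](C(=O)c2ccc(O)cc2O)[C@@H](c2ccccc2)[C@@H]1c1ccccc1 | target

**Step count and risk**
Total step count: 4. Longest linear sequence: 4 (1 → 2 → 4 → 6 → 7).

Steps most likely to fail:

1. Step 3 (Proposed new method). What may go wrong: a ground-state enone is a poorer trap for the catalyst-bound triplet than a styrene or diene. The triplet may then decay by E/Z isomerisation, turnover and enantiofacial discrimination may be low, the partner may approach in the cis-diphenyl sense, or the Lewis acid may promote oxa-Michael closure of the chalcone to the flavanone. Fallback with known chemistry, setting out from 4 and coming back at 6: 4 is dimerised without chiral control by visible-light triplet sensitisation (fac-Ir(ppy)3, MeCN, blue LEDs), a known head-to-head photodimerisation of chalcones. It should pass through diradical 5 and its mirror image (2S,3S)-2,3-bis[4-(benzyloxy)-2-hydroxybenzoyl]-1,4-diphenylbutane-1,4-diyl F1. A short DBU equilibration in CH2Cl2 should move any C1/C2 epimers into the all-trans series. The racemate, that is 6 and its enantiomer [(1S,2S,3R,4R)-3,4-diphenylcyclobutane-1,2-diyl]bis{[4-(benzyloxy)-2-hydroxyphenyl]methanone} F2, is then resolved by preparative SFC on a polysaccharide chiral stationary phase, and 6 goes on to step 4.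

2. Step 4. What may go wrong: over-reduction of the aryl ketones at the benzylic carbonyl carbon, or incomplete cleavage through poor solubility or catalyst poisoning by the polyphenol. Fallback setting out from 6 and coming back at 7: the reductive cleavage is replaced by an electrophilic one. BCl3 (excess) with pentamethylbenzene as benzyl-cation scavenger in CH2Cl2 at −78 °C, then a MeOH quench, should dealkylate both ethers by a Lewis-acid SN1-type mechanism that cannot reduce the ketones. No new compound lies on this path.

3. Step 2. What may go wrong: slow condensation because the ketone is deactivated as its phenoxide, and cyclisation of the chalcone to the flavanone during long base exposure or on acidification. Fallback setting out from 2 and 3 and coming back at 4: a directed, kinetic aldol replaces the thermodynamic condensation. The O,C-dianion of 2 (LiHMDS 2.2 equiv, THF, −78 °C) is added to 3 to give racemic 1-[4-(benzyloxy)-2-hydroxyphenyl]-3-hydroxy-3-phenylpropan-1-one F3. This is dehydrated in a separate, short E1cB step (Ba(OH)2, MeOH, 0 °C to rt) to 4.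

**Further compounds**
F1 | step 3 | (2S,3S)-2,3-bis[4-(benzyloxy)-2-hydroxybenzoyl]-1,4-diphenylbutane-1,4-diyl (triplet diradical, not isolated) | O=C(c1ccc(OCc2ccccc2)cc1O)[C@@H]([CH]c1ccccc1)[C@@H](C(=O)c1ccc(OCc2ccccc2)cc1O)[CH]c1ccccc1
F2 | step 3 | [(1S,2S,3R,4R)-3,4-diphenylcyclobutane-1,2-diyl]bis{[4-(benzyloxy)-2-hydroxyphenyl]methanone} | O=C(c1ccc(OCc2ccccc2)cc1O)[C@@H]1[C@@H](C(=O)c2ccc(OCc3ccccc3)cc2O)[C@H](c2ccccc2)[C@H]1c1ccccc1
F0 | step 4 | none | none
F3 | step 2 | 1-[4-(benzyloxy)-2-hydroxyphenyl]-3-hydroxy-3-phenylpropan-1-one (racemic) | O=C(CC(O)c1ccccc1)c1ccc(OCc2ccccc2)cc1O
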